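**Retrosynthetic overview**

- Ring numbering used throughout: O1, C2 (methyl), C3 (formyl carbon C7), C4 (arm C8H2–C9 ester), C5 (CO2Me), C6. The strategy rests on C4 being both a ring carbon and the β-carbon of the C8–C9 ester arm, with C5 two atoms from O1 through C6.
- The only ring, the pyran, is therefore closed at C4–C5 by 6-exo addition of a C5 radical, tethered to O1 as a C6 bromoacetal, onto a C4=C8 enoate (Ueno–Stork).
- After closure: C6 acetal to C5=C6 enol ether, C5 trichloroacetylation and methanolysis to the methyl ester, C7 PMB ether to the aldehyde, then release of the catechol.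
- Before closure: the enoate comes from a Horner–Wadsworth–Emmons union of a C2–C4/C7 aldehyde with the hydroxytyrosyl phosphonoacetate; C2 comes from methyl (S)-3-hydroxybutanoate and C3 from an anti-selective Fráter–Seebach alkylation with PMBOCH2Cl.

Key step: step 11

Remark (assumption): p-methoxybenzyl chloromethyl ether is too labile to be relied on as a purchased reagent, so it is made in steps 1 and 2. The acetal carbon C6 is carried as a mixture of epimers and drawn without configuration until it becomes trigonal in step 12. Abbreviations: PMB = 4-methoxybenzyl, TBS = tert-butyldimethylsilyl.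

**Route**

Step 1
Reactants: 1 p-methoxybenzyl alcohol; 2 chloromethyl methyl sulfide
Product: 4 p-methoxybenzyl methylthiomethyl ether (PMBOCH2SMe), via sodium 4-methoxybenzyl alkoxide 3 (not isolated)
Conditions: NaH, THF, 0 °C; then 2, NaI (cat.), 0 °C → rt
Reagents that add atoms: none
Why: Williamson etherification of the sodium alkoxide with the α-chloro sulfide (iodide-assisted) is the standard entry to such O,S-acetals and should be clean.

Step 2
Reactants: 4 p-methoxybenzyl methylthiomethyl ether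
Product: 5 p-methoxybenzyl chloromethyl ether (PMBOCH2Cl)
Conditions: SO2Cl2 (1.0 equiv), CH2Cl2, −78 °C; volatiles removed in vacuo, used crude at once
Reagents that add atoms: sulfuryl chloride, ClS(Cl)(=O)=O
Why: Chlorinolysis of the O,S-acetal (S-chlorosulfonium formation, loss of MeSCl) is the established way to alkoxymethyl chlorides and should give the labile chloromethyl ether without touching the anisyl ring at low temperature.

Step 3
Reactants: 6 methyl (S)-3-hydroxybutanoate; 5 p-methoxybenzyl chloromethyl ether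
Product: 8 methyl (2S,3S)-3-hydroxy-2-{[(4-methoxybenzyl)oxy]methyl}butanoate, via dilithium alkoxide enolate 7 (not isolated)
Conditions: LiN(i-Pr)2 (2.2 equiv), THF, −78 → −20 °C; then 5, THF, −78 → −20 °C; aq. NH4Cl
Reagents that add atoms: none
Why: Fráter–Seebach alkylation, in which the reactive alkoxymethyl chloride attacks the chelated dianion on the face opposite the carbinol methyl group, should set the new centre (ring C3) anti to the existing one (ring C2).

Step 4
Reactants: 8 methyl (2S,3S)-3-hydroxy-2-{[(4-methoxybenzyl)oxy]methyl}butanoate; 9 ethyl vinyl ether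
Product: 10 methyl (2S,3S)-3-(2-bromo-1-ethoxyethoxy)-2-{[(4-methoxybenzyl)oxy]methyl}butanoate (both acetal epimers)
Conditions: NBS, 9 (excess), CH2Cl2, −40 → 0 °C
Reagents that add atoms: N-bromosuccinimide, O=C1CCC(=O)N1Br
Why: Bromoacetalisation, in which the secondary alcohol captures the bromo-oxocarbenium ion formed from NBS and the vinyl ether, should install the O1–C6–C5 tether; the new acetal centre is uncontrolled and is erased later.

Step 5
Reactants: 10 methyl (2S,3S)-3-(2-bromo-1-ethoxyethoxy)-2-{[(4-methoxybenzyl)oxy]methyl}butanoate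
Product: 11 (2S,3S)-3-(2-bromo-1-ethoxyethoxy)-2-{[(4-methoxybenzyl)oxy]methyl}butan-1-ol
Conditions: i-Bu2AlH (2.5 equiv), CH2Cl2, −78 → −20 °C; aq. potassium sodium tartrate
Reagents that add atoms: none
Why: Hydride reduction of the methyl ester to the primary alcohol should leave the alkyl bromide, the mixed acetal and the PMB ether untouched at low temperature; full reduction followed by reoxidation is chosen over a partial reduction for reliability.

Step 6
Reactants: 11 (2S,3S)-3-(2-bromo-1-ethoxyethoxy)-2-{[(4-methoxybenzyl)oxy]methyl}butan-1-ol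
Product: 12 (2S,3S)-3-(2-bromo-1-ethoxyethoxy)-2-{[(4-methoxybenzyl)oxy]methyl}butanal
Conditions: Dess–Martin periodinane, NaHCO3, CH2Cl2, 0 °C → rt; used crude
Reagents that add atoms: none
Why: Dess–Martin oxidation under buffered, base-free conditions should give the α-branched aldehyde without epimerisation of the α-centre or β-elimination of either alkoxy group.

Step 7
Reactants: 13 hydroxytyrosol
Product: 14 tert-butyl{2-[3,4-bis(tert-butyldimethylsilyloxy)phenyl]ethoxy}dimethylsilane (tris-TBS hydroxytyrosol)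
Conditions: TBSCl (3.5 equiv), imidazole, DMF, rt
Reagents that add atoms: tert-butyldimethylsilyl chloride, CC(C)(C)[Si](C)(C)Cl
Why: Exhaustive silylation of the two phenols and the primary alcohol is routine and sets up their differentiation in the next step.

Step 8
Reactants: 14 tris-TBS hydroxytyrosol
Product: 15 2-[3,4-bis(tert-butyldimethylsilyloxy)phenyl]ethanol
Conditions: CSA (0.1 equiv), MeOH/CH2Cl2 (1:1), 0 °C
Reagents that add atoms: none
Why: Acid-catalysed methanolysis should cleave the primary alkyl silyl ether much faster than the acid-robust aryl silyl ethers, freeing only the primary alcohol.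

Step 9
Reactants: 15 2-[3,4-bis(tert-butyldimethylsilyloxy)phenyl]ethanol; 16 (diethoxyphosphoryl)acetic acid
Product: 17 2-[3,4-bis(tert-butyldimethylsilyloxy)phenyl]ethyl (diethoxyphosphoryl)acetate
Conditions: DCC, DMAP (cat.), CH2Cl2, 0 °C → rt
Reagents that add atoms: none
Why: Steglich esterification of the primary alcohol with the phosphonoacetic acid should give the olefination reagent, with the aryl silyl ethers inert.

Step 10
Reactants: 12 (2S,3S)-3-(2-bromo-1-ethoxyethoxy)-2-{[(4-methoxybenzyl)oxy]methyl}butanal; 17 2-[3,4-bis(tert-butyldimethylsilyloxy)phenyl]ethyl (diethoxyphosphoryl)acetate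
Product: 18 2-[3,4-bis(tert-butyldimethylsilyloxy)phenyl]ethyl (2E,4S,5S)-5-(2-bromo-1-ethoxyethoxy)-4-{[(4-methoxybenzyl)oxy]methyl}hex-2-enoate (both acetal epimers)
Conditions: LiCl, i-Pr2NEt, MeCN, rt
Reagents that add atoms: none
Why: Horner–Wadsworth–Emmons olefination under the mild LiCl/amine (Masamune–Roush) conditions should give the E-enoate from the α-branched aldehyde without epimerisation, β-elimination or loss of the aryl silyl ethers.

Step 11
Reactants: 18 the bromoacetal E-enoate
Product: 19 2-[3,4-bis(tert-butyldimethylsilyloxy)phenyl]ethyl 2-[(2S,3S,4R)-6-ethoxy-3-{[(4-methoxybenzyl)oxy]methyl}-2-methyloxan-4-yl]acetate (both C6 epimers)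
Conditions: Bu3SnH (1.3 equiv, syringe pump), AIBN (0.2 equiv), benzene (0.01 M), 80 °C
Reagents that add atoms: none
Why: The tin radical abstracts bromine from 18, and the primary C5 radical, held two atoms from O1 by the C6 acetal, adds to C4, the β-carbon of the C4=C8 enoate; the resulting C8 α-ester radical takes hydrogen from Bu3SnH and carries the chain. This is a Ueno–Stork haloacetal radical cyclisation in its 6-exo variant onto an α,β-unsaturated ester. The oxane ring (O1, C2, C3, C4, C5, C6) closes in the 6-exo-trig mode, favoured over 7-endo attack at C8 because the nucleophilic alkyl radical is polarity-matched with the electron-poor β-carbon. The new centre C4 is controlled by the C2 and C3 centres through a chair-like transition state with the C2 methyl, the C3 CH2OPMB group and the enoate arm all equatorial, which places C4 trans to C3 and cis to C2; C6 forms as a mixture and is erased in step 12. The step needs cyclisation to outrun direct reduction of the open-chain radical and 1,5-hydrogen transfer from C3–H, which the activated E-enoate and slow stannane addition at high dilution should secure.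

Step 12
Reactants: 19 the 6-ethoxyoxane
Product: 20 2-[3,4-bis(tert-butyldimethylsilyloxy)phenyl]ethyl 2-[(2S,3S,4S)-3-{[(4-methoxybenzyl)oxy]methyl}-2-methyl-3,4-dihydro-2H-pyran-4-yl]acetate
Conditions: TMSOTf (1.5 equiv), i-Pr2NEt (2 equiv), CH2Cl2, −20 → 0 °C
Reagents that add atoms: none
Why: Silyl triflate-mediated acetal-to-enol-ether elimination, in which the ethoxy group leaves as TMSOEt and the amine removes a C5 proton from the ring oxocarbenium ion, should give the C5=C6 enol ether and leave C2–C4 untouched.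

Step 13
Reactants: 20 the dihydropyran; 21 trichloroacetyl chloride
Product: 22 2-[3,4-bis(tert-butyldimethylsilyloxy)phenyl]ethyl 2-[(2S,3S,4R)-3-{[(4-methoxybenzyl)oxy]methyl}-2-methyl-5-(trichloroacetyl)-3,4-dihydro-2H-pyran-4-yl]acetate
Conditions: 21 (1.5 equiv), pyridine, CH2Cl2, 0 °C → rt
Reagents that add atoms: none
Why: Electrophilic C-acylation of the enol ether at its nucleophilic β-carbon C5, followed by loss of the C5 proton to pyridine, is a standard functionalisation of cyclic enol ethers and should give the β-alkoxyvinyl trichloromethyl ketone.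

Step 14
Reactants: 22 the trichloromethyl ketone
Product: 23 methyl (2S,3S,4R)-4-{2-[2-(3,4-bis(tert-butyldimethylsilyloxy)phenyl)ethoxy]-2-oxoethyl}-3-{[(4-methoxybenzyl)oxy]methyl}-2-methyl-3,4-dihydro-2H-pyran-5-carboxylate
Conditions: MeOH, Et3N, DMAP (cat.), CH2Cl2, rt
Reagents that add atoms: methanol, CO
Why: Haloform-type cleavage, in which methanol adds to the ketone and trichloromethanide leaves as chloroform, should give the methyl ester under amine conditions mild enough to spare the phenethyl ester and the aryl silyl ethers.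

Step 15
Reactants: 23 the PMB ether methyl ester
Product: 24 methyl (2S,3S,4R)-4-{2-[2-(3,4-bis(tert-butyldimethylsilyloxy)phenyl)ethoxy]-2-oxoethyl}-3-(hydroxymethyl)-2-methyl-3,4-dihydro-2H-pyran-5-carboxylate
Conditions: DDQ, CH2Cl2/H2O (10:1), 0 °C; used crude at once
Reagents that add atoms: none
Why: Oxidative PMB cleavage by DDQ (benzylic hydride abstraction, then hydrolysis) should free the C7 alcohol while the electron-poor β-alkoxyacrylate and the silyl ethers survive; immediate oxidation forestalls lactonisation onto the C9 ester.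

Step 16
Reactants: 24 the C7 alcohol
Product: 25 methyl (2S,3R,4R)-4-{2-[2-(3,4-bis(tert-butyldimethylsilyloxy)phenyl)ethoxy]-2-oxoethyl}-3-formyl-2-methyl-3,4-dihydro-2H-pyran-5-carboxylate
Conditions: Dess–Martin periodinane, NaHCO3, CH2Cl2, 0 °C
Reagents that add atoms: none
Why: Dess–Martin oxidation under buffered conditions should give the C7 aldehyde without disturbing C3, whose substituent already sits in the favoured equatorial, trans arrangement.

Step 17
Reactants: 25 the bis-TBS aldehyde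
Product: 26 2-(3,4-dihydroxyphenyl)ethyl 2-[(2S,3R,4R)-3-formyl-5-(methoxycarbonyl)-2-methyl-3,4-dihydro-2H-pyran-4-yl]acetate (CNP0172886.1)
Conditions: HF·pyridine, pyridine, THF, 0 °C → rt; work-up under argon
Reagents that add atoms: none
Why: Fluoride cleavage of the two aryl silyl ethers with buffered HF·pyridine should release the catechol without base, so that the aldehyde α-centre, both esters and the enol ether are preserved.

**Compound list**

1 | p-methoxybenzyl alcohol | COc1ccc(CO)cc1 | starting material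
2 | chloromethyl methyl sulfide | CSCCl | starting material
3 | sodium 4-methoxybenzyl alkoxide | COc1ccc(C[O-])cc1.[Na+] | intermediate (not isolated)
4 | p-methoxybenzyl methylthiomethyl ether | COc1ccc(COCSC)cc1 | intermediate
5 | p-methoxybenzyl chloromethyl ether | COc1ccc(COCCl)cc1 | intermediate
6 | methyl (S)-3-hydroxybutanoate | C[C@H](O)CC(=O)OC | starting material
7 | dilithium alkoxide enolate of 6 | C[C@H](O[Li])/C=C(\O[Li])OC | intermediate (not isolated)
8 | methyl (2S,3S)-3-hydroxy-2-{[(4-methoxybenzyl)oxy]methyl}butanoate | C[C@H](O)[C@H](COCc1ccc(OC)cc1)C(=O)OC | intermediate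
9 | ethyl vinyl ether | CCOC=C | starting material
10 | methyl (2S,3S)-3-(2-bromo-1-ethoxyethoxy)-2-{[(4-methoxybenzyl)oxy]methyl}butanoate | C[C@H](OC(OCC)CBr)[C@H](COCc1ccc(OC)cc1)C(=O)OC | intermediate
11 | (2S,3S)-3-(2-bromo-1-ethoxyethoxy)-2-{[(4-methoxybenzyl)oxy]methyl}butan-1-ol | C[C@H](OC(OCC)CBr)[C@H](COCc1ccc(OC)cc1)CO | intermediate
12 | (2S,3S)-3-(2-bromo-1-ethoxyethoxy)-2-{[(4-methoxybenzyl)oxy]methyl}butanal | C[C@H](OC(OCC)CBr)[C@H](COCc1ccc(OC)cc1)C=O | intermediate
13 | hydroxytyrosol | OCCc1ccc(O)c(O)c1 | starting material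
14 | tris-TBS hydroxytyrosol | CC(C)(C)[Si](C)(C)OCCc1ccc(O[Si](C)(C)C(C)(C)C)c(O[Si](C)(C)C(C)(C)C)c1 | intermediate
15 | 2-[3,4-bis(tert-butyldimethylsilyloxy)phenyl]ethanol | OCCc1ccc(O[Si](C)(C)C(C)(C)C)c(O[Si](C)(C)C(C)(C)C)c1 | intermediate
16 | (diethoxyphosphoryl)acetic acid | CCOP(=O)(OCC)CC(=O)O | starting material
17 | 2-[3,4-bis(tert-butyldimethylsilyloxy)phenyl]ethyl (diethoxyphosphoryl)acetate | CCOP(=O)(OCC)CC(=O)OCCc1ccc(O[Si](C)(C)C(C)(C)C)c(O[Si](C)(C)C(C)(C)C)c1 | intermediate
18 | 2-[3,4-bis(TBSO)phenyl]ethyl (2E,4S,5S)-5-(2-bromo-1-ethoxyethoxy)-4-{[(4-methoxybenzyl)oxy]methyl}hex-2-enoate | C[C@H](OC(OCC)CBr)[C@H](COCc1ccc(OC)cc1)/C=C/C(=O)OCCc1ccc(O[Si](C)(C)C(C)(C)C)c(O[Si](C)(C)C(C)(C)C)c1 | intermediate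
19 | 2-[3,4-bis(TBSO)phenyl]ethyl 2-[(2S,3S,4R)-6-ethoxy-3-{[(4-methoxybenzyl)oxy]methyl}-2-methyloxan-4-yl]acetate | C1C(OCC)O[C@@H](C)[C@H](COCc2ccc(OC)cc2)[C@H]1CC(=O)OCCc1ccc(O[Si](C)(C)C(C)(C)C)c(O[Si](C)(C)C(C)(C)C)c1 | intermediate
20 | 2-[3,4-bis(TBSO)phenyl]ethyl 2-[(2S,3S,4S)-3-{[(4-methoxybenzyl)oxy]methyl}-2-methyl-3,4-dihydro-2H-pyran-4-yl]acetate | C1=CO[C@@H](C)[C@H](COCc2ccc(OC)cc2)[C@H]1CC(=O)OCCc1ccc(O[Si](C)(C)C(C)(C)C)c(O[Si](C)(C)C(C)(C)C)c1 | intermediate
21 | trichloroacetyl chloride | ClC(Cl)(Cl)C(Cl)=O | starting material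
22 | 2-[3,4-bis(TBSO)phenyl]ethyl 2-[(2S,3S,4R)-3-{[(4-methoxybenzyl)oxy]methyl}-2-methyl-5-(trichloroacetyl)-3,4-dihydro-2H-pyran-4-yl]acetate | ClC(Cl)(Cl)C(=O)C1=CO[C@@H](C)[C@H](COCc2ccc(OC)cc2)[C@H]1CC(=O)OCCc1ccc(O[Si](C)(C)C(C)(C)C)c(O[Si](C)(C)C(C)(C)C)c1 | intermediate
23 | methyl (2S,3S,4R)-4-{2-[2-(3,4-bis(TBSO)phenyl)ethoxy]-2-oxoethyl}-3-{[(4-methoxybenzyl)oxy]methyl}-2-methyl-3,4-dihydro-2H-pyran-5-carboxylate | COC(=O)C1=CO[C@@H](C)[C@H](COCc2ccc(OC)cc2)[C@H]1CC(=O)OCCc1ccc(O[Si](C)(C)C(C)(C)C)c(O[Si](C)(C)C(C)(C)C)c1 | intermediate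
24 | methyl (2S,3S,4R)-4-{2-[2-(3,4-bis(TBSO)phenyl)ethoxy]-2-oxoethyl}-3-(hydroxymethyl)-2-methyl-3,4-dihydro-2H-pyran-5-carboxylate | COC(=O)C1=CO[C@@H](C)[C@H](CO)[C@H]1CC(=O)OCCc1ccc(O[Si](C)(C)C(C)(C)C)c(O[Si](C)(C)C(C)(C)C)c1 | intermediate
25 | methyl (2S,3R,4R)-4-{2-[2-(3,4-bis(TBSO)phenyl)ethoxy]-2-oxoethyl}-3-formyl-2-methyl-3,4-dihydro-2H-pyran-5-carboxylate | COC(=O)C1=CO[C@@H](C)[C@H](C=O)[C@H]1CC(=O)OCCc1ccc(O[Si](C)(C)C(C)(C)C)c(O[Si](C)(C)C(C)(C)C)c1 | intermediate
26 | 2-(3,4-dihydroxyphenyl)ethyl 2-[(2S,3R,4R)-3-formyl-5-(methoxycarbonyl)-2-methyl-3,4-dihydro-2H-pyran-4-yl]acetate | COC(=O)C1=CO[C@@H](C)[C@H](C=O)[C@H]1CC(=O)OCCc1ccc(O)c(O)c1 | target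

**Step count and risks**

Total step count: 17. Longest linear sequence: 14 steps (steps 1–6 and 10–17, from p-methoxybenzyl alcohol 1); 12 steps counted from methyl (S)-3-hydroxybutanoate 6.

Steps most likely to fail:

1. Step 11 (radical closure). The open-chain C5 radical may be reduced by the stannane before it cyclises, may shift a hydrogen from the allylic C3–H, or may close with weak facial discrimination at C4. The fallback closes the same C4–C5 bond by a polar, reversible reaction and sets out from 18. Zn dust with NH4Cl in EtOH at 60 °C should remove the bromoacetal by reductive β-elimination and give 2-[3,4-bis(TBSO)phenyl]ethyl (2E,4S,5S)-5-hydroxy-4-{[(4-methoxybenzyl)oxy]methyl}hex-2-enoate F1. Acylation with methyl malonyl chloride and pyridine in CH2Cl2 should give the mixed malonate F2. NaH in THF should then close the δ-lactone, methyl 2-oxooxane-3-carboxylate F3, by intramolecular Michael addition (6-exo-trig); because this addition is reversible, the all-equatorial arrangement at C2, C3 and C4 should prevail at equilibrium. O-Triflation (NaH, PhNTf2, THF) should give the ketene acetal triflate F4. Formate reduction catalysed by Pd(OAc)2 and PPh3 (HCO2H, Et3N, DMF, 60 °C) should replace the triflate by hydrogen and arrive at 23, so steps 12–14 are bypassed as well.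

2. Step 14 (methanolysis). Amine-promoted methanolysis may also transesterify the phenethyl ester or strip the base-labile aryl silyl ethers before the vinylogous trichloromethyl ketone is consumed. The fallback installs the C5 carbon at the aldehyde level and sets out from 20. Vilsmeier–Haack formylation at C5 (POCl3, DMF, CH2Cl2, 0 °C; aq. NaOAc) should give the 5-formyl dihydropyran F5. Pinnick oxidation (NaClO2, NaH2PO4, 2-methyl-2-butene, t-BuOH/H2O) should give the 5-carboxylic acid F6. Methylation with TMSCHN2 in MeOH/toluene should arrive at 23 under conditions that are never basic.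

3. Step 12 (acetal to enol ether). The silyl triflate may ionise the acetal at the ring oxygen and open the ring, or may cleave the PMB ether. The fallback goes through the lactol and sets out from 19. Mild hydrolysis (AcOH/THF/H2O, 45 °C) should give the 6-hydroxyoxane (lactol) F7. MsCl and Et3N in CH2Cl2 (0 °C → reflux) should convert it into the anomeric mesylate F8, which is not isolated and should eliminate to the C5=C6 enol ether, arriving at 20.

**Further compounds**

F1 | step 11 | 2-[3,4-bis(TBSO)phenyl]ethyl (2E,4S,5S)-5-hydroxy-4-{[(4-methoxybenzyl)oxy]methyl}hex-2-enoate | C[C@H](O)[C@H](COCc1ccc(OC)cc1)/C=C/C(=O)OCCc1ccc(O[Si](C)(C)C(C)(C)C)c(O[Si](C)(C)C(C)(C)C)c1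
F2 | step 11 | (2S,3S,4E)-6-{2-[3,4-bis(TBSO)phenyl]ethoxy}-3-{[(4-methoxybenzyl)oxy]methyl}-6-oxohex-4-en-2-yl methyl propanedioate | C[C@H](OC(=O)CC(=O)OC)[C@H](COCc1ccc(OC)cc1)/C=C/C(=O)OCCc1ccc(O[Si](C)(C)C(C)(C)C)c(O[Si](C)(C)C(C)(C)C)c1
F3 | step 11 | methyl (4R,5S,6S)-4-{2-[2-(3,4-bis(TBSO)phenyl)ethoxy]-2-oxoethyl}-5-{[(4-methoxybenzyl)oxy]methyl}-6-methyl-2-oxooxane-3-carboxylate (C3 epimers) | COC(=O)C1C(=O)O[C@@H](C)[C@H](COCc2ccc(OC)cc2)[C@H]1CC(=O)OCCc1ccc(O[Si](C)(C)C(C)(C)C)c(O[Si](C)(C)C(C)(C)C)c1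
F4 | step 11 | methyl (2S,3S,4R)-4-{2-[2-(3,4-bis(TBSO)phenyl)ethoxy]-2-oxoethyl}-3-{[(4-methoxybenzyl)oxy]methyl}-2-methyl-6-{[(trifluoromethyl)sulfonyl]oxy}-3,4-dihydro-2H-pyran-5-carboxylate | COC(=O)C1=C(OS(=O)(=O)C(F)(F)F)O[C@@H](C)[C@H](COCc2ccc(OC)cc2)[C@H]1CC(=O)OCCc1ccc(O[Si](C)(C)C(C)(C)C)c(O[Si](C)(C)C(C)(C)C)c1
F5 | step 14 | 2-[3,4-bis(TBSO)phenyl]ethyl 2-[(2S,3S,4R)-5-formyl-3-{[(4-methoxybenzyl)oxy]methyl}-2-methyl-3,4-dihydro-2H-pyran-4-yl]acetate | O=CC1=CO[C@@H](C)[C@H](COCc2ccc(OC)cc2)[C@H]1CC(=O)OCCc1ccc(O[Si](C)(C)C(C)(C)C)c(O[Si](C)(C)C(C)(C)C)c1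
F6 | step 14 | (2S,3S,4R)-4-{2-[2-(3,4-bis(TBSO)phenyl)ethoxy]-2-oxoethyl}-3-{[(4-methoxybenzyl)oxy]methyl}-2-methyl-3,4-dihydro-2H-pyran-5-carboxylic acid | OC(=O)C1=CO[C@@H](C)[C@H](COCc2ccc(OC)cc2)[C@H]1CC(=O)OCCc1ccc(O[Si](C)(C)C(C)(C)C)c(O[Si](C)(C)C(C)(C)C)c1
F7 | step 12 | 2-[3,4-bis(TBSO)phenyl]ethyl 2-[(2S,3S,4R)-6-hydroxy-3-{[(4-methoxybenzyl)oxy]methyl}-2-methyloxan-4-yl]acetate (both anomers) | C1C(O)O[C@@H](C)[C@H](COCc2ccc(OC)cc2)[C@H]1CC(=O)OCCc1ccc(O[Si](C)(C)C(C)(C)C)c(O[Si](C)(C)C(C)(C)C)c1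
F8 | step 12 | 2-[3,4-bis(TBSO)phenyl]ethyl 2-[(2S,3S,4R)-6-(methanesulfonyloxy)-3-{[(4-methoxybenzyl)oxy]methyl}-2-methyloxan-4-yl]acetate (not isolated) | C1C(OS(C)(=O)=O)O[C@@H](C)[C@H](COCc2ccc(OC)cc2)[C@H]1CC(=O)OCCc1ccc(O[Si](C)(C)C(C)(C)C)c(O[Si](C)(C)C(C)(C)C)c1
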